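**Retrosynthetic overview**
- Feature: in ring B the carbinol carbon C1 and the diarylmethine carbon C4 are both benzylic and stand 1,4 to each other. C1–O, C2, C3 and C4 therefore map onto a 2,5-diaryl oxolane in which the naphthyl-side C–O bond is exchanged for the C4–C4a bond.
- Last disconnection: the naphthol MOM ether. Key disconnection: C4–C4a, back to a trans-(2S,5S)-2-(2-bromo-3-methoxyphenyl)-5-naphthyl oxolane (Br/Mg exchange, then nickel-catalysed invertive C–O arylation).
- The oxolane comes from an (S)-γ-aryl lactol acetate and a 2-metallated 1-MOM-oxy-8-methoxynaphthalene (trans-selective C-arylation). The lactone comes from a Stetter keto ester by asymmetric transfer hydrogenation.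
- Ring order: ring A and the naphthalene are bought; the oxolane is built first as a temporary ring; ring B is then closed at its expense.

Key step: step 7

Remark: tetralin numbering is used for the target (C1 carbinol, C4 diarylmethine, C5 methoxy) and the SMILES is read as the trans-(1S,4R) isomer; the lactol acetate and the α-bromo ether derived from it are handled as anomeric mixtures, since that centre is flattened in the arylation.

**Route**

Step 1
Reactants: 1 2-bromo-3-methoxybenzaldehyde; 2 methyl acrylate
Product: 3 methyl 4-(2-bromo-3-methoxyphenyl)-4-oxobutanoate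
Conditions: 3-benzyl-5-(2-hydroxyethyl)-4-methylthiazolium chloride (20 mol %), Et3N, DMF, 70 °C
Reagents that add atoms: none
Why: Stetter reaction, in which the carbene-derived acyl anion equivalent of the aldehyde adds 1,4 to the acrylate, and the ortho bromide should slow the competing benzoin dimerisation.

Step 2
Reactants: 3 methyl 4-(2-bromo-3-methoxyphenyl)-4-oxobutanoate
Product: 5 (5S)-5-(2-bromo-3-methoxyphenyl)oxolan-2-one, via hydroxy ester 4 (not isolated)
Conditions: RuCl[(S,S)-TsDPEN](p-cymene) (1 mol %), HCO2H/Et3N (5:2), DMF, 40 °C; then TsOH·H2O (cat.), PhMe, 50 °C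
Reagents that add atoms: none
Why: Noyori asymmetric transfer hydrogenation of the aryl ketone, where the (S,S)-ligand should deliver hydride in the same sense as for acetophenone (aryl as the large group) to set the (S)-carbinol, which then lactonises.

Step 3
Reactants: 5 (5S)-5-(2-bromo-3-methoxyphenyl)oxolan-2-one
Product: 7 (5S)-5-(2-bromo-3-methoxyphenyl)oxolan-2-yl acetate (C2 epimer mixture), via aluminium lactolate 6 (not isolated)
Conditions: i-Bu2AlH, CH2Cl2, −78 °C; then pyridine, DMAP, Ac2O, −78 → 0 °C; aq. potassium sodium tartrate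
Reagents that add atoms: acetic anhydride CC(=O)OC(C)=O
Why: Rychnovsky reductive acetylation, in which the tetrahedral aluminium lactolate is stable at −78 °C and is acetylated in the flask, leaving the aryl bromide and the C5 centre untouched.

Step 4
Reactants: 8 naphthalene-1,8-diol
Product: 9 8-methoxynaphthalen-1-ol
Conditions: MeI (1.05 equiv), K2CO3, acetone, rt
Reagents that add atoms: iodomethane CI
Why: Williamson etherification that should stop at the mono-ether, because the remaining hydroxyl is hydrogen-bonded to the peri oxygen and is much less acidic than the first.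

Step 5
Reactants: 9 8-methoxynaphthalen-1-ol
Product: 10 1-methoxy-8-(methoxymethoxy)naphthalene
Conditions: NaH, DMF, 0 °C; MOMCl, 0 °C → rt
Reagents that add atoms: chloromethyl methyl ether COCCl
Why: Williamson-type MOM protection of the sodium naphtholate, using a strong base to break the peri hydrogen bond; the MOM ether protects the naphthol and later directs the metalation.

Step 6
Reactants: 7 (5S)-5-(2-bromo-3-methoxyphenyl)oxolan-2-yl acetate; 10 1-methoxy-8-(methoxymethoxy)naphthalene
Product: 14 (2S,5S)-2-(2-bromo-3-methoxyphenyl)-5-[8-methoxy-1-(methoxymethoxy)naphthalen-2-yl]oxolane, via naphthyllithium 11 (not isolated), via naphthylmagnesium bromide 12 (not isolated), via bromo oxolane 13 (not isolated)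
Conditions: 10 (1.5 equiv), n-BuLi (1.4 equiv), TMEDA, THF, 0 °C; MgBr2·OEt2, 0 °C; separately 7, TMSBr (1.0 equiv), CH2Cl2, −78 °C; add the Grignard solution to the bromide, −78 → −40 °C
Reagents that add atoms: none
Why: Directed ortho-metalation (OMOM outranks OMe as directing group, so C2 is lithiated), transmetalation to magnesium and Grignard C-arylation of the ionising α-bromo ether (C-glycosylation type), in which the bulky nucleophile should attack the oxocarbenium carbon on the face anti to the existing aryl group and so set the new centre as S (2,5-trans).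

Step 7
Reactants: 14 (2S,5S)-2-(2-bromo-3-methoxyphenyl)-5-[8-methoxy-1-(methoxymethoxy)naphthalen-2-yl]oxolane
Product: 16 (1S,4R)-5-methoxy-4-[8-methoxy-1-(methoxymethoxy)naphthalen-2-yl]-1,2,3,4-tetrahydronaphthalen-1-ol, via arylmagnesium chloride 15 (not isolated)
Conditions: i-PrMgCl·LiCl (1.3 equiv), THF, 0 °C → rt; evaporate, PhMe; Ni(cod)2 (10 mol %), 1,2-bis(diphenylphosphino)ethane (12 mol %), rt → 50 °C; aq. NH4Cl
Reagents that add atoms: none
Why: Proposed new method: Br/Mg exchange gives arylmagnesium 15, whose magnesium sits on the oxolane oxygen in a five-membered chelate and so activates the ether for SN2-type oxidative addition of zerovalent nickel into the naphthylic C5–O bond on the face opposite to oxygen (inversion); the tethered aryl group then moves from magnesium to nickel and C–C reductive elimination with retention forms C4–C4a. The closest known reaction type is the intermolecular nickel-catalysed stereospecific ring-opening Kumada coupling of 2-aryl oxolanes with Grignard reagents, which runs with inversion; what is new is that the Grignard carbon is carried by the aryl group on the other α-carbon of the same ether. Ring B closes by reductive elimination from a seven-membered aryl(naphthylmethyl)nickel metallacycle, so that the five-membered ether is traded for the six-membered carbocycle and the C1 alkoxide is released. The C4 centre is controlled by the stereospecific inversion at the former oxolane C5 (5S becomes 4R), while C1 is the untouched oxolane C2, so the trans ether should give the trans-(1S,4R) tetralol. The step needs site selectivity for the naphthylmethyl C–O bond over the phenyl-type benzylic C2–O bond and over the aryl C–OMe and C–OMOM bonds, which the much faster oxidative addition into π-extended benzylic ethers and the mild diphosphine conditions should secure, and the position of the bromide fixes the new aryl bond between OMe and the ring carbon. Removal of 2-bromopropane before the nickel is added and the chelating diphosphine should suppress isopropyl cross-coupling and β-hydride elimination.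

Step 8
Reactants: 16 (1S,4R)-5-methoxy-4-[8-methoxy-1-(methoxymethoxy)naphthalen-2-yl]-1,2,3,4-tetrahydronaphthalen-1-ol
Product: 17 (1S,4R)-4-(1-hydroxy-8-methoxynaphthalen-2-yl)-5-methoxy-1,2,3,4-tetrahydronaphthalen-1-ol
Conditions: 3 M aq. HCl, THF, rt → 40 °C
Reagents that add atoms: none
Why: Acid hydrolysis of the aryl methoxymethyl acetal, which should proceed under conditions too mild to ionise the C1 benzylic alcohol, since the 5-methoxy group is meta to C8a and gives the C1 cation no conjugative support.

**Compound list**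
1 | 2-bromo-3-methoxybenzaldehyde | COc1cccc(C=O)c1Br | starting material
2 | methyl acrylate | C=CC(=O)OC | starting material
3 | methyl 4-(2-bromo-3-methoxyphenyl)-4-oxobutanoate | COC(=O)CCC(=O)c1cccc(OC)c1Br | intermediate
4 | methyl (4S)-4-(2-bromo-3-methoxyphenyl)-4-hydroxybutanoate | COC(=O)CC[C@@H](c1cccc(OC)c1Br)O | intermediate
5 | (5S)-5-(2-bromo-3-methoxyphenyl)oxolan-2-one | O=C1CC[C@@H](c2cccc(OC)c2Br)O1 | intermediate
6 | bis(2-methylpropyl)aluminium (5S)-5-(2-bromo-3-methoxyphenyl)oxolan-2-olate | CC(C)C[Al](CC(C)C)OC1CC[C@@H](c2cccc(OC)c2Br)O1 | intermediate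
7 | (5S)-5-(2-bromo-3-methoxyphenyl)oxolan-2-yl acetate (C2 epimer mixture) | CC(=O)OC1CC[C@@H](c2cccc(OC)c2Br)O1 | intermediate
8 | naphthalene-1,8-diol | Oc1cccc2cccc(O)c12 | starting material
9 | 8-methoxynaphthalen-1-ol | COc1cccc2cccc(O)c12 | intermediate
10 | 1-methoxy-8-(methoxymethoxy)naphthalene | COCOc1cccc2cccc(OC)c12 | intermediate
11 | [8-methoxy-1-(methoxymethoxy)naphthalen-2-yl]lithium | [Li]c1ccc2cccc(OC)c2c1OCOC | intermediate
12 | bromo[8-methoxy-1-(methoxymethoxy)naphthalen-2-yl]magnesium | Br[Mg]c1ccc2cccc(OC)c2c1OCOC | intermediate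
13 | (5S)-2-bromo-5-(2-bromo-3-methoxyphenyl)oxolane (C2 epimer mixture) | BrC1CC[C@@H](c2cccc(OC)c2Br)O1 | intermediate
14 | (2S,5S)-2-(2-bromo-3-methoxyphenyl)-5-[8-methoxy-1-(methoxymethoxy)naphthalen-2-yl]oxolane | COc1cccc([C@@H]2CC[C@@H](c3ccc4cccc(OC)c4c3OCOC)O2)c1Br | intermediate
15 | chloro{2-methoxy-6-[(2S,5S)-5-[8-methoxy-1-(methoxymethoxy)naphthalen-2-yl]oxolan-2-yl]phenyl}magnesium | COc1cccc([C@@H]2CC[C@@H](c3ccc4cccc(OC)c4c3OCOC)O2)c1[Mg]Cl | intermediate
16 | (1S,4R)-5-methoxy-4-[8-methoxy-1-(methoxymethoxy)naphthalen-2-yl]-1,2,3,4-tetrahydronaphthalen-1-ol | COc1cccc2c1[C@@H](c1ccc3cccc(OC)c3c1OCOC)CC[C@@H]2O | intermediate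
17 | (1S,4R)-4-(1-hydroxy-8-methoxynaphthalen-2-yl)-5-methoxy-1,2,3,4-tetrahydronaphthalen-1-ol | COc1cccc2c1[C@@H](c1ccc3cccc(OC)c3c1O)CC[C@@H]2O | target

**Step count**
Total: 8 steps. Longest linear sequence: 6 steps (steps 1, 2, 3, 6, 7, 8); the naphthalene branch (steps 4, 5) joins at step 6.

**Steps most likely to fail**

1. Step 7 (proposed new method). What may go wrong:
- protonation of the hindered arylmagnesium before nickel engages the ether;
- β-hydride elimination from the naphthylmethylnickel intermediate;
- oxidative addition at the wrong C–O bond;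
- erosion of stereospecificity through a radical or ionised naphthylic intermediate.

Fallback by known chemistry, setting out from lactone 5 and coming back at 16. Weinreb aminolysis (MeNH(OMe)·HCl, AlMe3, CH2Cl2) opens 5 to (4S)-4-(2-bromo-3-methoxyphenyl)-4-hydroxy-N-methoxy-N-methylbutanamide F1. Silylation (TBSCl, imidazole, DMF) gives (4S)-4-(2-bromo-3-methoxyphenyl)-4-[(tert-butyldimethylsilyl)oxy]-N-methoxy-N-methylbutanamide F2. Br/Li exchange (t-BuLi, THF, −78 °C) triggers a Parham cyclisation onto the Weinreb amide to give (4S)-4-[(tert-butyldimethylsilyl)oxy]-8-methoxy-3,4-dihydronaphthalen-1(2H)-one F3. Naphthyllithium 11, premixed with CeCl3 to limit enolisation, adds to the ketone to give (4S)-4-[(tert-butyldimethylsilyl)oxy]-8-methoxy-1-[8-methoxy-1-(methoxymethoxy)naphthalen-2-yl]-1,2,3,4-tetrahydronaphthalen-1-ol F4. Burgess reagent (PhMe, 50 °C) dehydrates it to tert-butyl({(1S)-5-methoxy-4-[8-methoxy-1-(methoxymethoxy)naphthalen-2-yl]-1,2-dihydronaphthalen-1-yl}oxy)dimethylsilane F5. TBAF (THF, 0 °C) frees (1S)-5-methoxy-4-[8-methoxy-1-(methoxymethoxy)naphthalen-2-yl]-1,2-dihydronaphthalen-1-ol F6, which is kept neutral to avoid aromatisation. Hydroxyl-directed hydrogenation with [Ir(cod)(PCy3)(py)]PF6 and H2 in CH2Cl2 should deliver hydrogen to C4 from the face of the C1 hydroxyl, placing the naphthyl group trans, and so give 16.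

2. Step 6. What may go wrong:
- poor facial selectivity in the attack on the oxocarbenium carbon (cis/trans mixture);
- elimination of the α-bromo ether to the dihydrofuran by the basic Grignard reagent;
- lithiation next to OMe instead of OMOM.

Fallback, setting out from keto ester 3 (with naphthyllithium 11 made from 10) and coming back at 14. Transfer hydrogenation of 3 with the enantiomeric catalyst RuCl[(R,R)-TsDPEN](p-cymene) gives methyl (4R)-4-(2-bromo-3-methoxyphenyl)-4-hydroxybutanoate F7, which lactonises to (5R)-5-(2-bromo-3-methoxyphenyl)oxolan-2-one F8. Addition of 11 (THF, −78 °C) opens the lactone to (4R)-4-(2-bromo-3-methoxyphenyl)-4-hydroxy-1-[8-methoxy-1-(methoxymethoxy)naphthalen-2-yl]butan-1-one F9. Mesylation (MsCl, Et3N, CH2Cl2, −30 °C) gives (1R)-1-(2-bromo-3-methoxyphenyl)-4-[8-methoxy-1-(methoxymethoxy)naphthalen-2-yl]-4-oxobutyl methanesulfonate F10, used crude. Corey–Bakshi–Shibata reduction ((R)-Me-CBS oxazaborolidine, BH3·SMe2, THF, −20 °C) should give (1R,4S)-1-(2-bromo-3-methoxyphenyl)-4-hydroxy-4-[8-methoxy-1-(methoxymethoxy)naphthalen-2-yl]butyl methanesulfonate F11. KOt-Bu (THF, 0 °C) then closes the oxolane by intramolecular Williamson substitution with inversion at the aryl-bearing carbon (R to S). Both centres of 14 are thus set by reagent control and an SN2 step, not by facial selectivity.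

3. Step 1. What may go wrong:
- slow formation of the acyl anion equivalent from the ortho-substituted aldehyde;
- benzoin self-condensation;
- polymerisation of the acrylate.

Fallback, setting out from aldehyde 1 and coming back at lactone 5. Brown allylation with (−)-Ipc2B(allyl), the antipode that gives the (S)-carbinol from aryl aldehydes, gives (1S)-1-(2-bromo-3-methoxyphenyl)but-3-en-1-ol F12. Hydroboration–oxidation (9-BBN, THF; NaOH, H2O2) gives (1S)-1-(2-bromo-3-methoxyphenyl)butane-1,4-diol F13. TEMPO/PhI(OAc)2 (CH2Cl2) oxidises the primary alcohol and then the resulting lactol to lactone 5.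

**Further compounds**
F1 | step 7 | (4S)-4-(2-bromo-3-methoxyphenyl)-4-hydroxy-N-methoxy-N-methylbutanamide | COc1cccc([C@@H](O)CCC(=O)N(C)OC)c1Br
F2 | step 7 | (4S)-4-(2-bromo-3-methoxyphenyl)-4-[(tert-butyldimethylsilyl)oxy]-N-methoxy-N-methylbutanamide | COc1cccc([C@@H](O[Si](C)(C)C(C)(C)C)CCC(=O)N(C)OC)c1Br
F3 | step 7 | (4S)-4-[(tert-butyldimethylsilyl)oxy]-8-methoxy-3,4-dihydronaphthalen-1(2H)-one | COc1cccc2c1C(=O)CC[C@@H]2O[Si](C)(C)C(C)(C)C
F4 | step 7 | (4S)-4-[(tert-butyldimethylsilyl)oxy]-8-methoxy-1-[8-methoxy-1-(methoxymethoxy)naphthalen-2-yl]-1,2,3,4-tetrahydronaphthalen-1-ol (C1 epimers) | COc1cccc2c1C(O)(c1ccc3cccc(OC)c3c1OCOC)CC[C@@H]2O[Si](C)(C)C(C)(C)C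
F5 | step 7 | tert-butyl({(1S)-5-methoxy-4-[8-methoxy-1-(methoxymethoxy)naphthalen-2-yl]-1,2-dihydronaphthalen-1-yl}oxy)dimethylsilane | COc1cccc2c1C(c1ccc3cccc(OC)c3c1OCOC)=CC[C@@H]2O[Si](C)(C)C(C)(C)C
F6 | step 7 | (1S)-5-methoxy-4-[8-methoxy-1-(methoxymethoxy)naphthalen-2-yl]-1,2-dihydronaphthalen-1-ol | COc1cccc2c1C(c1ccc3cccc(OC)c3c1OCOC)=CC[C@@H]2O
F7 | step 6 | methyl (4R)-4-(2-bromo-3-methoxyphenyl)-4-hydroxybutanoate | COC(=O)CC[C@H](c1cccc(OC)c1Br)O
F8 | step 6 | (5R)-5-(2-bromo-3-methoxyphenyl)oxolan-2-one | O=C1CC[C@H](c2cccc(OC)c2Br)O1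
F9 | step 6 | (4R)-4-(2-bromo-3-methoxyphenyl)-4-hydroxy-1-[8-methoxy-1-(methoxymethoxy)naphthalen-2-yl]butan-1-one | COc1cccc([C@H](O)CCC(=O)c2ccc3cccc(OC)c3c2OCOC)c1Br
F10 | step 6 | (1R)-1-(2-bromo-3-methoxyphenyl)-4-[8-methoxy-1-(methoxymethoxy)naphthalen-2-yl]-4-oxobutyl methanesulfonate | COc1cccc([C@H](OS(C)(=O)=O)CCC(=O)c2ccc3cccc(OC)c3c2OCOC)c1Br
F11 | step 6 | (1R,4S)-1-(2-bromo-3-methoxyphenyl)-4-hydroxy-4-[8-methoxy-1-(methoxymethoxy)naphthalen-2-yl]butyl methanesulfonate | COc1cccc([C@H](OS(C)(=O)=O)CC[C@H](O)c2ccc3cccc(OC)c3c2OCOC)c1Br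
F12 | step 1 | (1S)-1-(2-bromo-3-methoxyphenyl)but-3-en-1-ol | COc1cccc([C@@H](O)CC=C)c1Br
F13 | step 1 | (1S)-1-(2-bromo-3-methoxyphenyl)butane-1,4-diol | COc1cccc([C@@H](O)CCCO)c1Br
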